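Germacrane locants are used throughout: ring C1–C10, C11–C13 for the lactone carbons, C14 on C10 and C15 on C4. Systematic names of the bicyclic compounds carry naphthalene locants, and the text says which germacrane carbon is meant. Nothing in this proposal has been run; every outcome is an expectation.

## Analysis of the target

Compound 40 is a germacranolide: a cyclodeca-1(10),4-diene (C1–C10) fused across C6–C7 to an α-methylene-γ-butyrolactone (O–C6, C7, C11, C12, exocyclic C13). The ring carries three contiguous stereocentres, C6 (R), C7 (R) and C8 (S). H6 and H7 are anti, so the lactone is trans-fused, and the C8 oxygen is trans to the C11 branch when C7 and C8 are viewed as neighbours in a six-membered ring. The fourth centre is the (S) carbon of the 2-methylbutanoate on O8, remote and brought in intact. Both ring alkenes are trisubstituted and cis with respect to the ring; they are E by the sequence rule only because C14 (aldehyde) and C15 (acetoxymethyl) are oxidised. The sensitive groups are the two Michael acceptors (enal, methylene lactone), the allylic acetate, and the C8 ester next to the lactone, where a free O8 could translactonise. The difficulty lies in the medium ring (entropy and transannular reactions), in the geometry of two trisubstituted alkenes, and in telling apart three oxidised carbons (C12, C14, C15) and three different acyl groups. The strategy rests on one feature: C1–C6 with C15 on C4 are the carbon pattern of a p-tolyl ring, and C7–C10 are a four-carbon bridge from C6 back to C1. The ten-membered ring is therefore a tetralin whose ring-fusion bond C1–C6 has been cut, with oxygen left on exactly the two carbons (C1, C6) that later carry the enal alkene and the lactone oxygen.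

## Retrosynthetic reasoning

**C15–O.** The acetate of 40 comes from alcohol 39, and 39 from the C15-methyl compound 38 by a selenium-mediated allylic oxidation. This is placed last because at that stage C4=C5 is the only alkene not conjugated to a carbonyl. The ene/[2,3] sequence also delivers the hydroxymethyl group trans to C6, which is the ring-cis geometry of the target, whatever the geometry of the precursor alkene.

**O8 acyl and C14 aldehyde.** Ester 38 is cut at the O8–acyl bond to alcohol 36 and acid 37. Enal 36 comes from diol 35 by oxidation of the allylic alcohol only, and 35 from the bis-silyl ether 34. The C8 ester cannot be carried earlier because it would not survive the enolate and hydride steps.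

**C11=C13.** The methylene of 34 is cut back to lactone 31 (enolate Mannich reaction and elimination). It is done while O8 and O14 are silyl ethers, since the base would destroy the esters and the enal.

**Lactone C12–O6.** Lactone 31 is opened to the 1,4-diol 29 (oxidative lactonisation, retention at C6). The 6R carbinol of 29 is traced through 28 and 27 to the 6S alcohol 26 by an inversion. The hydride reduction that creates C6 is expected to give the 6S epimer (25 from 24), so an inversion is planned and not left to chance.

**C14 oxidation level and C6–O.** Diol 25 comes from keto ester 24 by one hydride reduction of both the enoate and the enone. This has to precede the lactone, because no later ester could be reduced selectively.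

**C1–H and the C4=C5 alkene.** Enoate 24 is the reduction product of enol triflate 23, which keeps the alkene geometry. The conjugated enone of 23 is traced to the β,γ-unsaturated ketone 19 through the tertiary alcohol 21 (Markovnikov hydration, then β-elimination). An equilibration is not relied on, because conjugated cis-enones in ten-membered rings cannot become planar and are not reliably favoured over their β,γ-isomers.

**C1–O.** Enol triflate 19 comes from the β-keto ester 18. The chelated enolate places O1 and C14 on the same side, which is the geometry the C1=C10 alkene needs.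

**C1–C6 (key disconnection).** Diketone 18 is reconnected between C1 and C6 to the hexahydronaphthalene 16. In the forward sense the ten-membered ring is not closed; it is uncovered by cleaving the alkene shared by two six-membered rings. This avoids a macrocyclisation and fixes the position of the second alkene at C3=C4.

**Arene.** Diene 16 is the silylated methyl ester of acid 14, the Birch product of tetralin 13. The dissolving-metal step needs C14 as a carboxylate and C12 as an alcohol, which is why 13 is made from lactone acid 12 (C12 in a lactone, C14 a free acid) and 12 from hydroxy diester 10.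

**C7 and C8.** Alcohol 10 comes from dihydronaphthalene 8 by asymmetric hydroboration. Syn addition to a rigid bicyclic styrene sets the trans relation, and the reagent sets the absolute sense.

**Carbon skeleton.** Alkene 8 comes from tetralone 5 and bromoacetate 6 (C7–C11 bond). Tetralone 5 comes from diester 3 by Friedel–Crafts closure (C6–C7 bond), and 3 from arylacetate 1 and acrylate 2 (C9–C10 bond).

## Alternatives that were turned down

**Alternative 1:** The ring is cut at C2–C3, the central bond of the 1,5-diene. The forward step is a zerovalent-nickel coupling of the two primary allylic bromides of the seco lactone A2, head to head, to give the ten-membered lactone A1.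
- For it: the lactone and C6–C8 are set on an open chain, the route is convergent, and C14 and C15 are already oxygenated and distinguished by two silyl groups. On that last point it is stronger than the chosen route, which passes C14 through ester, alcohol and aldehyde and oxidises C15 late.
- Against it: allylnickel intermediates interconvert between η3 and η1 forms, so the geometry of both trisubstituted alkenes can scramble. Head-to-tail coupling gives smaller, vinyl-branched rings. The closure must beat oligomerisation at high dilution, and the nickel reagents are stoichiometric and air-sensitive or toxic.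
- Comparison: the chosen route lets the ring appear by bond cleavage, with no entropic price and no doubt about where the alkenes are at that moment. It pays with a longer functional-group sequence afterwards.

**Alternative 2:** The ring is cut at C7–C8. Indium metal or a divalent chromium salt turns the bromomethyl butenolide of aldehyde A4 into an allylmetal whose γ-carbon (C7) adds to the C8 aldehyde, giving hydroxy lactone A3.
- For it: one step closes the ring, creates C7 and C8 and unveils the exocyclic methylene. C6 comes from the butenolide, and only acylations remain. In end-game brevity, and in avoiding a separate methylenation, it is clearly stronger than the chosen route.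
- Against it: two stereocentres are set inside a macrocyclisation. Attack anti to the C6 substituent is plausible, but the C8 carbinol depends on how a cyclic transition state folds into a ten-membered ring. The β,γ-unsaturated aldehyde can enolise or conjugate, and the open-chain precursor needs two stereodefined trisubstituted alkenes of the less accessible geometry.
- Comparison: the chosen route fixes C7/C8 by syn-hydroboration on a rigid bicycle before any medium ring exists. It takes one alkene from the arene and the other from a chelated enolate.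

**Alternative 3:** In the forward sense C8–C9 is formed and C1–C6 is broken by an anionic oxy-Cope rearrangement of the cis-1,2-dialkenylcyclohexenol A6 as its potassium alkoxide. The resulting ten-membered enolate is alkylated at C7 with bromoacetate A7 to give dienone A5.
- For it: it is also a six-to-ten ring expansion with no macrocyclisation, the sigmatropic shift transfers chirality to C8, and C11/C12 enter in the same flask. A5 already has the C6 ketone conjugated to C4=C5 and both C14 and C15 oxygenated, where the chosen route must move an alkene and oxidise C15 late. On these points it is stronger.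
- Against it: A6 needs an enol ether of defined geometry next to a cis alkenyl group on a doubly allylic tertiary carbinol, which is a long preparation. The geometry of C1=C10 and the configuration of C8 both hang on a chair-versus-boat preference. The face of enolate alkylation sets C7 in a flexible ring, and the C6 reduction problem remains.
- Comparison: the chosen route starts from cheap achiral aromatics, sets C7/C8 in a rigid system and fixes C1=C10 by chelation, not by a pericyclic preference.

Key step: step 10

## Remarks on the chemistry (assumptions)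

- The facial sense of IpcBH2 in step 4 is taken from the empirical model for 1-substituted cycloalkenes (reagent from (+)-α-pinene gives the S carbinol).
- Hydride attack on enone 24 in step 15 is taken to follow the Felkin–Anh, peripheral-attack model and to give the 6S alcohol, so an inversion (step 17) is built in.
- The elimination in step 13 is written for the ring-cis enone; the geometry of C4=C5 is set anew in step 25.

## Route

Step 1
Reactants: 1 methyl 2-(4-methylphenyl)acetate; 2 tert-butyl acrylate
Product: 3 5-tert-butyl 1-methyl 2-(4-methylphenyl)pentanedioate (racemic)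
Conditions: KOtBu (0.1 equiv), THF, 0 °C; 1 in 1.3-fold excess
Reagents that add atoms: none
Why: Base-catalysed Michael addition of the arylacetate enolate to the acrylate forms C9–C10; catalytic base and excess 1 suppress a second addition, and the tert-butyl ester keeps the two carboxyl groups distinguishable.

Step 2
Reactants: 3 5-tert-butyl 1-methyl 2-(4-methylphenyl)pentanedioate
Product: 5 methyl 6-methyl-4-oxo-1,2,3,4-tetrahydronaphthalene-1-carboxylate (racemic), via acid 4 (not isolated)
Conditions: CF3CO2H, CH2Cl2, rt; evaporate; then P2O5/MeSO3H (Eaton's reagent), 40 °C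
Reagents that add atoms: none
Why: Acidolysis removes only the tert-butyl ester; the acylium ion of 4 then closes a six-membered ring by intramolecular Friedel–Crafts acylation at the only position it can reach (ortho to the benzylic carbon), forming C6–C7 with the methyl group ending on C4.

Step 3
Reactants: 5 methyl 6-methyl-4-oxo-1,2,3,4-tetrahydronaphthalene-1-carboxylate; 6 ethyl bromoacetate
Product: 8 methyl 4-(2-ethoxy-2-oxoethyl)-6-methyl-1,2-dihydronaphthalene-1-carboxylate (racemic), via hydroxy ester 7 (not isolated)
Conditions: Zn (activated), THF, reflux; then TsOH·H2O (cat.), PhMe, 80 °C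
Reagents that add atoms: none
Why: The Reformatsky reagent adds to the ketone and not to the ester (C7–C11 bond); acid-catalysed dehydration of the tertiary benzylic alcohol gives the endocyclic styrene C7=C8 because the exocyclic alkylidene isomer suffers peri strain.

Step 4
Reactants: 8 methyl 4-(2-ethoxy-2-oxoethyl)-6-methyl-1,2-dihydronaphthalene-1-carboxylate
Product: 10 methyl (3S,4S)-4-(2-ethoxy-2-oxoethyl)-3-hydroxy-6-methyl-1,2,3,4-tetrahydronaphthalene-1-carboxylate (both C1 epimers), via alkylborane 9 (not isolated)
Conditions: IpcBH2 [from (+)-α-pinene], THF, −25 °C; then 30% H2O2, pH 7 phosphate buffer, 0 °C → rt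
Reagents that add atoms: hydrogen peroxide, OO
Why: Asymmetric hydroboration: boron goes to the less substituted C8 and hydrogen to C7 on the same face, so the C11 branch and O8 end up trans; the chiral monoalkylborane selects the alkene face (S carbinol by the model for 1-substituted cycloalkenes) and C–B oxidation proceeds with retention. The remote C10 centre is carried as both epimers and disappears in step 11.

Step 5
Reactants: 10 methyl (3S,4S)-4-(2-ethoxy-2-oxoethyl)-3-hydroxy-6-methyl-1,2,3,4-tetrahydronaphthalene-1-carboxylate
Product: 12 (3aS,9bS)-8-methyl-2-oxo-1,2,3a,4,5,9b-hexahydronaphtho[2,1-b]furan-5-carboxylic acid (trans-fused lactone; C5 epimers), via hydroxy diacid 11 (not isolated)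
Conditions: LiOH, THF/H2O, rt; then 1 M HCl to pH 1; TsOH·H2O (cat.), PhMe, 60 °C
Reagents that add atoms: lithium hydroxide, [Li+].[OH-]
Why: Saponification of both esters followed by acid-catalysed lactonisation; only the O8/C12 pair can close a γ-lactone, so C12 is marked as the reducible carboxyl while C14 stays a free acid.

Step 6
Reactants: 12 (3aS,9bS)-8-methyl-2-oxo-1,2,3a,4,5,9b-hexahydronaphtho[2,1-b]furan-5-carboxylic acid
Product: 13 (3S,4S)-3-hydroxy-4-(2-hydroxyethyl)-6-methyl-1,2,3,4-tetrahydronaphthalene-1-carboxylic acid (C1 epimers)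
Conditions: LiBH4, THF, 0 °C → rt; then 1 M HCl to pH 3
Reagents that add atoms: none
Why: LiBH4 reduces lactones to diols but leaves lithium carboxylates untouched, so C12 reaches the alcohol level while C14 stays an acid.

Step 7
Reactants: 13 (3S,4S)-3-hydroxy-4-(2-hydroxyethyl)-6-methyl-1,2,3,4-tetrahydronaphthalene-1-carboxylic acid
Product: 14 (3S,4S)-3-hydroxy-4-(2-hydroxyethyl)-6-methyl-1,2,3,4,5,8-hexahydronaphthalene-1-carboxylic acid (C1 epimers)
Conditions: Li, NH3(l)/THF, t-BuOH, −78 → −33 °C; NH4Cl; then NaH2PO4 to pH 4–5
Reagents that add atoms: none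
Why: Birch reduction; the carboxylate and alkoxides are inert, and protonation occurs at the unsubstituted, para-related C2 and C5, so the three alkyl-bearing carbons stay sp2 and the 1,4-diene has the tetrasubstituted C1=C6 and the trisubstituted C3=C4 alkene. Quenching with NH4Cl before warming prevents base-induced conjugation.

Step 8
Reactants: 14 (3S,4S)-3-hydroxy-4-(2-hydroxyethyl)-6-methyl-1,2,3,4,5,8-hexahydronaphthalene-1-carboxylic acid
Product: 15 methyl (3S,4S)-3-hydroxy-4-(2-hydroxyethyl)-6-methyl-1,2,3,4,5,8-hexahydronaphthalene-1-carboxylate (C1 epimers)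
Conditions: TMSCHN2, PhMe/MeOH 4:1, 0 °C
Reagents that add atoms: (trimethylsilyl)diazomethane, C[Si](C)(C)C=[N+]=[N-]
Why: O-Methylation of the carboxylic acid by the diazoalkane under neutral conditions; the alcohols and the skipped diene are not touched.

Step 9
Reactants: 15 methyl (3S,4S)-3-hydroxy-4-(2-hydroxyethyl)-6-methyl-1,2,3,4,5,8-hexahydronaphthalene-1-carboxylate
Product: 16 methyl (3S,4S)-3-(tert-butyldimethylsilyloxy)-4-[2-(tert-butyldimethylsilyloxy)ethyl]-6-methyl-1,2,3,4,5,8-hexahydronaphthalene-1-carboxylate (C1 epimers)
Conditions: TBSOTf, 2,6-lutidine, CH2Cl2, −78 → 0 °C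
Reagents that add atoms: tert-butyldimethylsilyl triflate, CC(C)(C)[Si](C)(C)OS(=O)(=O)C(F)(F)F
Why: Silylation of the primary (O12) and the hindered secondary (O8) alcohol with the reactive silyl triflate and a non-nucleophilic base.

Step 10
Reactants: 16 methyl (3S,4S)-3-(tert-butyldimethylsilyloxy)-4-[2-(tert-butyldimethylsilyloxy)ethyl]-6-methyl-1,2,3,4,5,8-hexahydronaphthalene-1-carboxylate
Product: 18 methyl (3Z,8S)-8-(tert-butyldimethylsilyloxy)-7-[2-(tert-butyldimethylsilyloxy)ethyl]-4-methyl-1,6-dioxocyclodec-3-ene-10-carboxylate (germacrane locants; C7 as in 16; C10 epimers), via primary ozonide 17 (not isolated)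
Conditions: O3 (about 1 equiv, titrated solution), CH2Cl2/MeOH 5:1, NaHCO3, Sudan Red 7B, −78 °C; then Me2S, −78 °C → rt
Reagents that add atoms: ozone, [O-][O+]=O
Why: Ozone adds as a 1,3-dipole to the ring-fusion alkene C1=C6 to give the primary ozonide 17, which fragments; the peroxidic material is reduced by Me2S, leaving ketones at C1 and C6. The closest known reaction type is the ozonolytic cleavage of the central alkene of 9,10-octalins and Birch-reduced tetralins to cyclodecane-1,6-diones. The ten-membered ring is not formed by an end-to-end closure but appears when the bond common to both six-membered rings is cut, so no cyclisation entropy or transannular strain has to be overcome in a ring-closing transition state. No stereocentre is created; C7 and C8 are untouched and C10 stays a mixture that is erased in step 11. The step needs attack at the tetrasubstituted alkene in preference to the trisubstituted C3=C4: ozone is electrophilic and the fully substituted alkene is the more electron-rich, but the preference is modest, so ozone is dosed as a titrated solution with an indicator dye and conversion is stopped short of completion with recovery of 16. The second requirement is a neutral, cold work-up (solid NaHCO3, Me2S), because the 1,6-diketone can close transannularly by aldol reaction to a hydroazulene; for the same reason 18 is used at once in step 11.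

Step 11
Reactants: 18 methyl (3Z,8S)-8-(tert-butyldimethylsilyloxy)-7-[2-(tert-butyldimethylsilyloxy)ethyl]-4-methyl-1,6-dioxocyclodec-3-ene-10-carboxylate
Product: 19 methyl (1(10)Z,3Z,8S)-8-(tert-butyldimethylsilyloxy)-7-[2-(tert-butyldimethylsilyloxy)ethyl]-4-methyl-6-oxo-1-(trifluoromethylsulfonyloxy)cyclodeca-1(10),3-diene-10-carboxylate
Conditions: NaH, Et2O, 0 °C; then Tf2O, −78 → 0 °C
Reagents that add atoms: trifluoromethanesulfonic anhydride, O=S(=O)(OS(=O)(=O)C(F)(F)F)C(F)(F)F
Why: The β-keto ester is by far the most acidic site; its sodium enolate is held as a chelate between O1 and the ester carbonyl, so O-sulfonylation gives the Z-enol triflate with C2 and C9 cis. Removing the C1 carbonyl also ends the risk of transannular aldol closure and erases the C10 centre.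

Step 12
Reactants: 19 enol triflate (as named in step 11)
Product: 21 methyl (1(10)Z,8S)-8-(tert-butyldimethylsilyloxy)-7-[2-(tert-butyldimethylsilyloxy)ethyl]-4-hydroxy-4-methyl-6-oxo-1-(trifluoromethylsulfonyloxy)cyclodec-1(10)-ene-10-carboxylate (C4 epimers), via silyl peroxide 20 (not isolated)
Conditions: Co(acac)2 (cat.), PhSiH3, O2 (1 atm), THF, 0 °C → rt; then PPh3
Reagents that add atoms: dioxygen, O=O
Why: Mukaiyama hydration: a cobalt hydride transfers a hydrogen atom to C3, the tertiary C4 radical is trapped by dioxygen and the peroxide is reduced, giving the Markovnikov alcohol. The tetrasubstituted, electron-poor enol triflate alkene does not accept a hydrogen atom, and the C4 configuration is irrelevant.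

Step 13
Reactants: 21 tertiary alcohol (as named in step 12)
Product: 23 methyl (1(10)Z,4Z,8S)-8-(tert-butyldimethylsilyloxy)-7-[2-(tert-butyldimethylsilyloxy)ethyl]-4-methyl-6-oxo-1-(trifluoromethylsulfonyloxy)cyclodeca-1(10),4-diene-10-carboxylate, via trifluoroacetate 22 (not isolated)
Conditions: (CF3CO)2O, pyridine, DMAP (cat.), CH2Cl2, 0 °C; then DBU, 0 °C → rt
Reagents that add atoms: none
Why: Acylation of the tertiary alcohol and E1cB elimination: the only acidic hydrogens next to the leaving group are those at C5, α to the C6 ketone, so the alkene is formed specifically at C4=C5 under kinetic control. This avoids relying on an equilibrium that does not reliably favour conjugated enones in ten-membered rings.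

Step 14
Reactants: 23 enone triflate (as named in step 13)
Product: 24 methyl (1(10)E,4Z,8S)-8-(tert-butyldimethylsilyloxy)-7-[2-(tert-butyldimethylsilyloxy)ethyl]-4-methyl-6-oxocyclodeca-1(10),4-diene-10-carboxylate
Conditions: Pd(OAc)2 (cat.), PPh3, HCO2H, Bu3N, DMF, 60 °C
Reagents that add atoms: none
Why: Palladium-catalysed formate reduction of the enol triflate (oxidative addition to zerovalent palladium, decarboxylation of the formate, reductive elimination) replaces the triflate by hydrogen with retention, giving the enoate with C2 trans to C14 and a ring-cis C1=C10.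

Step 15
Reactants: 24 keto enoate (as named in step 14)
Product: 25 (1(10)E,4Z,6S,8S)-8-(tert-butyldimethylsilyloxy)-7-[2-(tert-butyldimethylsilyloxy)ethyl]-10-(hydroxymethyl)-4-methylcyclodeca-1(10),4-dien-6-ol
Conditions: iBu2AlH, CH2Cl2, −78 °C; aq. potassium sodium tartrate
Reagents that add atoms: none
Why: The aluminium hydride reduces the enone 1,2 and the enoate to the allylic alcohol in one operation, before any other ester exists. Hydride is expected on the face anti to the ring bond C7–C8 with the C11 branch turned outward (Felkin–Anh arrangement, which is also the peripheral face), giving the 6S alcohol, the epimer that would close to a cis-fused lactone.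

Step 16
Reactants: 25 diol (as named in step 15)
Product: 26 (1(10)E,4Z,6S,8S)-8-(tert-butyldimethylsilyloxy)-7-[2-(tert-butyldimethylsilyloxy)ethyl]-10-[(tert-butyldiphenylsilyloxy)methyl]-4-methylcyclodeca-1(10),4-dien-6-ol
Conditions: TBDPSCl, imidazole, CH2Cl2, 0 °C
Reagents that add atoms: tert-butyl(chloro)diphenylsilane, CC(C)(C)[Si](Cl)(c1ccccc1)c1ccccc1
Why: The bulky silyl chloride reacts with the primary allylic O14 and not with the hindered secondary O6; the diphenyl group is chosen to outlast the later removal of the primary TBS ether.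

Step 17
Reactants: 26 allylic alcohol (as named in step 16)
Product: 27 (1(10)E,4Z,6R,8S)-8-(tert-butyldimethylsilyloxy)-7-[2-(tert-butyldimethylsilyloxy)ethyl]-10-[(tert-butyldiphenylsilyloxy)methyl]-4-methylcyclodeca-1(10),4-dien-6-yl 4-nitrobenzoate
Conditions: 4-O2NC6H4CO2H, PPh3, DIAD, PhMe, 0 °C → rt
Reagents that add atoms: 4-nitrobenzoic acid, OC(=O)c1ccc(cc1)[N+](=O)[O-]
Why: Mitsunobu inversion: the carboxylate displaces the oxyphosphonium group at C6 by SN2, turning 6S into 6R; the acidic nitrobenzoic acid is the standard partner for hindered alcohols, and the SN2′ path is disfavoured because the far allyl terminus C4 is fully substituted.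

Step 18
Reactants: 27 nitrobenzoate (as named in step 17)
Product: 28 (1(10)E,4Z,6R,8S)-8-(tert-butyldimethylsilyloxy)-7-[2-(tert-butyldimethylsilyloxy)ethyl]-10-[(tert-butyldiphenylsilyloxy)methyl]-4-methylcyclodeca-1(10),4-dien-6-ol
Conditions: K2CO3 (cat.), MeOH, 0 °C
Reagents that add atoms: none
Why: Transesterification of the activated aryl ester by methoxide at the acyl carbon leaves the C6–O bond and all three silyl ethers intact.

Step 19
Reactants: 28 allylic alcohol (as named in step 18)
Product: 29 (1(10)E,4Z,6R,8S)-8-(tert-butyldimethylsilyloxy)-10-[(tert-butyldiphenylsilyloxy)methyl]-7-(2-hydroxyethyl)-4-methylcyclodeca-1(10),4-dien-6-ol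
Conditions: HF·pyridine, pyridine, THF, 0 °C
Reagents that add atoms: none
Why: Buffered fluoride cleaves the unhindered primary TBS ether at O12 faster than the secondary TBS ether at O8 and the diphenylsilyl ether at O14.

Step 20
Reactants: 29 diol (as named in step 19)
Product: 31 (6R,8S)-8-(tert-butyldimethylsilyloxy)-14-(tert-butyldiphenylsilyloxy)germacra-1(10)E,4Z-dien-6,12-olide lacking C13 (trans-fused γ-lactone O6–C12), via lactol 30 (not isolated)
Conditions: TEMPO (cat.), PhI(OAc)2, CH2Cl2, rt
Reagents that add atoms: none
Why: Oxidative lactonisation: the oxoammonium salt oxidises the primary alcohol first, the aldehyde is captured by O6 as lactol 30, and this is oxidised to the lactone. The C6–O bond is not touched, so the 6R configuration gives the trans ring fusion (H6 and H7 anti).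

Step 21
Reactants: 31 lactone (as named in step 20)
Product: 34 (6R,8S)-8-(tert-butyldimethylsilyloxy)-14-(tert-butyldiphenylsilyloxy)germacra-1(10)E,4Z,11(13)-trien-6,12-olide, via Mannich base 32 (not isolated), via ammonium iodide 33 (not isolated)
Conditions: LiN(iPr)2, THF, −78 °C; CH2=NMe2+ I−, −78 °C → rt; then MeI, MeOH; then aq. NaHCO3, CH2Cl2
Reagents that add atoms: N,N-dimethylmethyleneiminium iodide (Eschenmoser's salt), C=[N+](C)C.[I-]
Why: The lactone enolate undergoes a Mannich reaction at C11; quaternisation and base-induced β-elimination of trimethylamine give the exocyclic methylene and erase the transient C11 centre. No β-leaving group is available to the enolate, and O8 and O14 are protected as silyl ethers.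

Step 22
Reactants: 34 methylene lactone (as named in step 21)
Product: 35 (6R,8S)-8,14-dihydroxygermacra-1(10)E,4Z,11(13)-trien-6,12-olide
Conditions: HF·pyridine, THF, 0 °C → rt
Reagents that add atoms: none
Why: Fluoride cleaves both remaining silyl ethers under acidic, non-nucleophilic conditions, which avoids conjugate addition to the methylene lactone and base-induced migration of the lactone to O8.

Step 23
Reactants: 35 diol (as named in step 22)
Product: 36 (6R,8S)-8-hydroxy-14-oxogermacra-1(10)E,4Z,11(13)-trien-6,12-olide
Conditions: MnO2, CH2Cl2, rt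
Reagents that add atoms: none
Why: MnO2 oxidises only the allylic primary alcohol, so the C14 enal forms with the alkene geometry kept and the saturated secondary O8 left free.

Step 24
Reactants: 36 hydroxy enal (as named in step 23); 37 (S)-2-methylbutanoic acid
Product: 38 (6R,8S)-8-[(S)-2-methylbutanoyloxy]-14-oxogermacra-1(10)E,4Z,11(13)-trien-6,12-olide
Conditions: EDC·HCl, DMAP, CH2Cl2, 0 °C → rt
Reagents that add atoms: none
Why: Carbodiimide (Steglich) esterification of the secondary alcohol; an α-branched alkanoic acid activated in this way is not expected to epimerise, and the short, cold reaction limits lactone migration to O8.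

Step 25
Reactants: 38 ester (as named in step 24)
Product: 39 (6R,8S)-15-hydroxy-8-[(S)-2-methylbutanoyloxy]-14-oxogermacra-1(10)E,4E,11(13)-trien-6,12-olide
Conditions: SeO2 (cat.), t-BuOOH, CH2Cl2, rt
Reagents that add atoms: tert-butyl hydroperoxide, CC(C)(C)OO; selenium dioxide, O=[Se]=O
Why: Selenium dioxide allylic oxidation: an ene reaction at the only alkene not conjugated to a carbonyl (C4=C5) takes a methyl hydrogen, and the [2,3]-sigmatropic shift returns the alkene and delivers oxygen to C15. The rearrangement places the hydroxymethyl group trans to the C6 substituent, which is the ring-cis geometry of the target.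

Step 26
Reactants: 39 allylic alcohol (as named in step 25)
Product: 40 target, (6R,7R,8S)-15-acetoxy-8-[(S)-2-methylbutanoyloxy]-14-oxogermacra-1(10)E,4E,11(13)-trien-6,12-olide
Conditions: Ac2O, pyridine, DMAP (cat.), CH2Cl2, 0 °C
Reagents that add atoms: acetic anhydride, CC(=O)OC(C)=O
Why: Acetylation of the only free hydroxyl group, a primary allylic alcohol, under mild acyl-transfer catalysis.

## Compound list

1 | methyl 2-(4-methylphenyl)acetate | COC(=O)Cc1ccc(C)cc1 | starting material
2 | tert-butyl acrylate | C=CC(=O)OC(C)(C)C | starting material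
3 | 5-tert-butyl 1-methyl 2-(4-methylphenyl)pentanedioate | COC(=O)C(CCC(=O)OC(C)(C)C)c1ccc(C)cc1 | intermediate
4 | 5-methoxy-4-(4-methylphenyl)-5-oxopentanoic acid | COC(=O)C(CCC(=O)O)c1ccc(C)cc1 | intermediate
5 | methyl 6-methyl-4-oxo-1,2,3,4-tetrahydronaphthalene-1-carboxylate | COC(=O)C1CCC(=O)c2cc(C)ccc12 | intermediate
6 | ethyl bromoacetate | BrCC(=O)OCC | starting material
7 | methyl 4-(2-ethoxy-2-oxoethyl)-4-hydroxy-6-methyl-1,2,3,4-tetrahydronaphthalene-1-carboxylate | CCOC(=O)CC1(O)CCC(C(=O)OC)c2ccc(C)cc12 | intermediate
8 | methyl 4-(2-ethoxy-2-oxoethyl)-6-methyl-1,2-dihydronaphthalene-1-carboxylate | CCOC(=O)CC1=CCC(C(=O)OC)c2ccc(C)cc12 | intermediate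
9 | alkyl(isopinocampheyl)borane from 8 (boron on C8, trans to the C7 side chain) | CCOC(=O)C[C@@H]1[C@@H](B[C@@H]3C[C@@H]4C[C@@H](C4(C)C)[C@H]3C)CC(C(=O)OC)c2ccc(C)cc12 | intermediate
10 | methyl (3S,4S)-4-(2-ethoxy-2-oxoethyl)-3-hydroxy-6-methyl-1,2,3,4-tetrahydronaphthalene-1-carboxylate | CCOC(=O)C[C@@H]1[C@@H](O)CC(C(=O)OC)c2ccc(C)cc12 | intermediate
11 | (3S,4S)-4-(carboxymethyl)-3-hydroxy-6-methyl-1,2,3,4-tetrahydronaphthalene-1-carboxylic acid | OC(=O)C[C@@H]1[C@@H](O)CC(C(=O)O)c2ccc(C)cc12 | intermediate
12 | (3aS,9bS)-8-methyl-2-oxo-1,2,3a,4,5,9b-hexahydronaphtho[2,1-b]furan-5-carboxylic acid | O=C1C[C@@H]2[C@@H](O1)CC(C(=O)O)c1ccc(C)cc12 | intermediate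
13 | (3S,4S)-3-hydroxy-4-(2-hydroxyethyl)-6-methyl-1,2,3,4-tetrahydronaphthalene-1-carboxylic acid | OCC[C@@H]1[C@@H](O)CC(C(=O)O)c2ccc(C)cc12 | intermediate
14 | (3S,4S)-3-hydroxy-4-(2-hydroxyethyl)-6-methyl-1,2,3,4,5,8-hexahydronaphthalene-1-carboxylic acid | OCC[C@@H]1[C@@H](O)CC(C(=O)O)C2=C1CC(C)=CC2 | intermediate
15 | methyl (3S,4S)-3-hydroxy-4-(2-hydroxyethyl)-6-methyl-1,2,3,4,5,8-hexahydronaphthalene-1-carboxylate | COC(=O)C1C[C@H](O)[C@@H](CCO)C2=C1CC=C(C)C2 | intermediate
16 | methyl (3S,4S)-3-(tert-butyldimethylsilyloxy)-4-[2-(tert-butyldimethylsilyloxy)ethyl]-6-methyl-1,2,3,4,5,8-hexahydronaphthalene-1-carboxylate | COC(=O)C1C[C@H](O[Si](C)(C)C(C)(C)C)[C@@H](CCO[Si](C)(C)C(C)(C)C)C2=C1CC=C(C)C2 | intermediate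
17 | primary ozonide (1,2,3-trioxolane across C1–C6) of 16 | COC(=O)C1C[C@H](O[Si](C)(C)C(C)(C)C)[C@@H](CCO[Si](C)(C)C(C)(C)C)C23OOOC13CC=C(C)C2 | intermediate
18 | ten-membered (3Z)-1,6-diketone with C10 methyl ester, 8-OTBS and 7-(2-TBSO-ethyl) | COC(=O)C1C[C@H](O[Si](C)(C)C(C)(C)C)[C@@H](CCO[Si](C)(C)C(C)(C)C)C(=O)C/C(C)=C\CC1=O | intermediate
19 | (1(10)Z,3Z)-enol triflate at C1 of 18, C6 ketone | COC(=O)/C1=C(\OS(=O)(=O)C(F)(F)F)C/C=C(C)\CC(=O)[C@H](CCO[Si](C)(C)C(C)(C)C)[C@@H](O[Si](C)(C)C(C)(C)C)C1 | intermediate
20 | C4 phenylsilyl peroxide of the hydration product | COC(=O)/C1=C(\OS(=O)(=O)C(F)(F)F)CCC(C)(OO[SiH2]c2ccccc2)CC(=O)[C@H](CCO[Si](C)(C)C(C)(C)C)[C@@H](O[Si](C)(C)C(C)(C)C)C1 | intermediate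
21 | C4 tertiary alcohol (β-hydroxy ketone), enol triflate retained | COC(=O)/C1=C(\OS(=O)(=O)C(F)(F)F)CCC(C)(O)CC(=O)[C@H](CCO[Si](C)(C)C(C)(C)C)[C@@H](O[Si](C)(C)C(C)(C)C)C1 | intermediate
22 | C4 trifluoroacetate of 21 | COC(=O)/C1=C(\OS(=O)(=O)C(F)(F)F)CCC(C)(OC(=O)C(F)(F)F)CC(=O)[C@H](CCO[Si](C)(C)C(C)(C)C)[C@@H](O[Si](C)(C)C(C)(C)C)C1 | intermediate
23 | (4Z)-enone (C4=C5–C6=O) with (1(10)Z)-enol triflate | COC(=O)/C1=C(\OS(=O)(=O)C(F)(F)F)CC/C(C)=C\C(=O)[C@H](CCO[Si](C)(C)C(C)(C)C)[C@@H](O[Si](C)(C)C(C)(C)C)C1 | intermediate
24 | (1(10)E,4Z)-keto enoate | COC(=O)/C1=C/CC/C(C)=C\C(=O)[C@H](CCO[Si](C)(C)C(C)(C)C)[C@@H](O[Si](C)(C)C(C)(C)C)C1 | intermediate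
25 | (6S,8S)-6,14-diol, 8-OTBS, 12-OTBS | OC/C1=C/CC/C(C)=C\[C@H](O)[C@H](CCO[Si](C)(C)C(C)(C)C)[C@@H](O[Si](C)(C)C(C)(C)C)C1 | intermediate
26 | (6S,8S)-6-ol, 14-OTBDPS, 8-OTBS, 12-OTBS | CC(C)(C)[Si](OC/C1=C/CC/C(C)=C\[C@H](O)[C@H](CCO[Si](C)(C)C(C)(C)C)[C@@H](O[Si](C)(C)C(C)(C)C)C1)(c1ccccc1)c1ccccc1 | intermediate
27 | (6R,8S)-6-(4-nitrobenzoate), 14-OTBDPS, 8-OTBS, 12-OTBS | CC(C)(C)[Si](OC/C1=C/CC/C(C)=C\[C@@H](OC(=O)c2ccc(cc2)[N+](=O)[O-])[C@H](CCO[Si](C)(C)C(C)(C)C)[C@@H](O[Si](C)(C)C(C)(C)C)C1)(c1ccccc1)c1ccccc1 | intermediate
28 | (6R,8S)-6-ol, 14-OTBDPS, 8-OTBS, 12-OTBS | CC(C)(C)[Si](OC/C1=C/CC/C(C)=C\[C@@H](O)[C@H](CCO[Si](C)(C)C(C)(C)C)[C@@H](O[Si](C)(C)C(C)(C)C)C1)(c1ccccc1)c1ccccc1 | intermediate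
29 | (6R,8S)-6,12-diol, 14-OTBDPS, 8-OTBS | CC(C)(C)[Si](OC/C1=C/CC/C(C)=C\[C@@H](O)[C@H](CCO)[C@@H](O[Si](C)(C)C(C)(C)C)C1)(c1ccccc1)c1ccccc1 | intermediate
30 | lactol (O6–C12 hemiacetal) of 29 | CC(C)(C)[Si](OC/C1=C/CC/C(C)=C\[C@H]2OC(O)C[C@@H]2[C@@H](O[Si](C)(C)C(C)(C)C)C1)(c1ccccc1)c1ccccc1 | intermediate
31 | trans-fused 6,12-lactone (no C13), 14-OTBDPS, 8-OTBS | CC(C)(C)[Si](OC/C1=C/CC/C(C)=C\[C@H]2OC(=O)C[C@@H]2[C@@H](O[Si](C)(C)C(C)(C)C)C1)(c1ccccc1)c1ccccc1 | intermediate
32 | C11 (dimethylamino)methyl lactone (Mannich base) | CC(C)(C)[Si](OC/C1=C/CC/C(C)=C\[C@H]2OC(=O)C(CN(C)C)[C@@H]2[C@@H](O[Si](C)(C)C(C)(C)C)C1)(c1ccccc1)c1ccccc1 | intermediate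
33 | C11 (trimethylammonio)methyl lactone iodide | CC(C)(C)[Si](OC/C1=C/CC/C(C)=C\[C@H]2OC(=O)C(C[N+](C)(C)C)[C@@H]2[C@@H](O[Si](C)(C)C(C)(C)C)C1)(c1ccccc1)c1ccccc1.[I-] | intermediate
34 | α-methylene lactone, 14-OTBDPS, 8-OTBS | CC(C)(C)[Si](OC/C1=C/CC/C(C)=C\[C@H]2OC(=O)C(=C)[C@@H]2[C@@H](O[Si](C)(C)C(C)(C)C)C1)(c1ccccc1)c1ccccc1 | intermediate
35 | α-methylene lactone 8,14-diol | OC/C1=C/CC/C(C)=C\[C@H]2OC(=O)C(=C)[C@@H]2[C@@H](O)C1 | intermediate
36 | 8-hydroxy C14 enal | O=C/C1=C/CC/C(C)=C\[C@H]2OC(=O)C(=C)[C@@H]2[C@@H](O)C1 | intermediate
37 | (S)-2-methylbutanoic acid | CC[C@H](C)C(=O)O | starting material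
38 | 8-O-[(S)-2-methylbutanoyl] C14 enal with C15 methyl | O=C/C1=C/CC/C(C)=C\[C@H]2OC(=O)C(=C)[C@@H]2[C@@H](OC(=O)[C@@H](C)CC)C1 | intermediate
39 | 15-hydroxy compound | O=C/C1=C/CC/C(CO)=C\[C@H]2OC(=O)C(=C)[C@@H]2[C@@H](OC(=O)[C@@H](C)CC)C1 | intermediate
40 | target (CNP0230988.8) | C=C1C(=O)O[C@@H]2/C=C(/COC(C)=O)CC/C=C(/C=O)C[C@H](OC(=O)[C@@H](C)CC)[C@@H]12 | target

## Step count and least certain steps

Total: 26 steps. Longest linear sequence: 26 steps (1 to 40; acid 37 is bought).

**Step 10 (key step).** Ozone may also attack the trisubstituted C3=C4 alkene, since the rate advantage of the tetrasubstituted alkene is modest. The hindered alkene may be epoxidised instead of cleaved, and the 1,6-diketone may close by transannular aldol reaction during work-up. Fallback: starting from 16, the ring-fusion alkene is epoxidised with mCPBA, which discriminates more strongly in favour of the tetrasubstituted alkene, to give the C1/C6 epoxide F1. F1 is hydrolysed and cleaved in one operation with periodic acid (H5IO6, aqueous THF, 0 °C), and the route is rejoined at 18.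

**Step 12.** Hydrogen-atom transfer may be slow or unselective at the hindered alkene, the peroxide may be reduced incompletely, and the β-hydroxy ketone may undergo retro-aldol ring opening. Fallback: starting from 19, oxymercuration with Hg(OAc)2 in aqueous THF gives the C3 organomercurial acetate F2 with the hydroxyl on C4. Radical demercuration with Bu3SnH, which leaves the ketone alone, returns to the route at 21.

**Step 15.** Facial selectivity in the reduction of the ten-membered enone may be poor or opposite to the model. Fallback: starting from 24, any (6R)-diol F3 that is formed is not wasted. It is silylated at O14 under the conditions of step 16 and is then identical with 28, so the route is rejoined at 28 without steps 17 and 18, while the 6S portion follows the main line.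

**Step 17.** The allylic oxyphosphonium ion may ionise (loss of stereospecificity), be attacked in the SN2′ sense or eliminate to a diene. Fallback: starting from 26, the carbinol is oxidised with MnO2 to the enone F4. F4 is reduced under reagent control with a CBS oxazaborolidine and BH3·SMe2, using the catalyst enantiomer that delivers hydride to the face avoided in step 15. The route is rejoined at 28.

**Step 25.** Oxidation may compete at the ring methylene C3, and the new alcohol may be over-oxidised to the C15 aldehyde. Fallback: starting from 38, ene-type chlorination with hypochlorous acid (Ca(OCl)2, CO2, CH2Cl2/H2O) moves the alkene to C4=C15 and gives the C5 allylic chloride F5. SN2′ displacement with CsOAc in DMF places the acetate on C15 and returns the alkene to C4=C5, rejoining the route at 40.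

**Step 4.** Enantiofacial control may be incomplete, in particular for the C10 epimer that is mismatched with the reagent, which would lower the enantiomeric purity of everything that follows. Fallback: starting from 8, hydroboration with BH3·SMe2 and oxidation give the racemic trans alcohol, that is 10 together with its (3R,4R)-enantiomer F6. Candida antarctica lipase B with vinyl acetate is expected to acylate the R carbinol to the acetate F7, and the unreacted alcohol is separated and rejoins the route at 10.

## Further compounds

F1 | step 10 | C1/C6 epoxide of 16 | COC(=O)C1C[C@H](O[Si](C)(C)C(C)(C)C)[C@@H](CCO[Si](C)(C)C(C)(C)C)C23OC13CC=C(C)C2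
F2 | step 12 | C3 acetoxymercurio C4 alcohol from 19 | COC(=O)/C1=C(\OS(=O)(=O)C(F)(F)F)CC([Hg]OC(C)=O)C(C)(O)CC(=O)[C@H](CCO[Si](C)(C)C(C)(C)C)[C@@H](O[Si](C)(C)C(C)(C)C)C1
F3 | step 15 | (6R,8S)-6,14-diol, the C6 epimer of 25 | OC/C1=C/CC/C(C)=C\[C@@H](O)[C@H](CCO[Si](C)(C)C(C)(C)C)[C@@H](O[Si](C)(C)C(C)(C)C)C1
F4 | step 17 | C6 enone with 14-OTBDPS, 8-OTBS, 12-OTBS | CC(C)(C)[Si](OC/C1=C/CC/C(C)=C\C(=O)[C@H](CCO[Si](C)(C)C(C)(C)C)[C@@H](O[Si](C)(C)C(C)(C)C)C1)(c1ccccc1)c1ccccc1
F5 | step 25 | 5-chloro-4(15)-ene from 38 | O=C/C1=C/CCC(=C)C(Cl)[C@H]2OC(=O)C(=C)[C@@H]2[C@@H](OC(=O)[C@@H](C)CC)C1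
F6 | step 4 | (3R,4R)-enantiomer of 10 | CCOC(=O)C[C@H]1[C@H](O)CC(C(=O)OC)c2ccc(C)cc12
F7 | step 4 | acetate of the (3R,4R)-alcohol | CCOC(=O)C[C@H]1[C@H](OC(C)=O)CC(C(=O)OC)c2ccc(C)cc12
A1 | alternative 1 | ten-membered cis,cis-diene lactone with 8-OTES, 15-OTBS, 14-OTBDPS | O=C1O[C@@H]2/C=C(/CO[Si](C)(C)C(C)(C)C)CC/C=C(/CO[Si](c3ccccc3)(c3ccccc3)C(C)(C)C)C[C@H](O[Si](CC)(CC)CC)[C@H]2C1
A2 | alternative 1 | seco bis(allylic bromide) lactone (bromides on C2 and C3) | O=C1O[C@H](/C=C(/CO[Si](C)(C)C(C)(C)C)CBr)[C@H](C1)[C@@H](O[Si](CC)(CC)CC)C/C(CO[Si](c1ccccc1)(c1ccccc1)C(C)(C)C)=C\CBr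
A3 | alternative 2 | 8-hydroxy α-methylene germacranolide with 15-OAc and 14-OTBS | C=C1C(=O)O[C@@H]2/C=C(/COC(C)=O)CC/C=C(/CO[Si](C)(C)C(C)(C)C)C[C@H](O)[C@@H]12
A4 | alternative 2 | 3-(bromomethyl)butenolide with tethered C8 aldehyde | O=C1O[C@H](/C=C(/COC(C)=O)CC/C=C(/CO[Si](C)(C)C(C)(C)C)CC=O)C=C1CBr
A5 | alternative 3 | ten-membered dienone with C7 tert-butoxycarbonylmethyl and 8-OPMB | O=C1/C=C(/CO[Si](C)(C)C(C)(C)C)CC/C=C(/CO[Si](c2ccccc2)(c2ccccc2)C(C)(C)C)C[C@H](OCc2ccc(OC)cc2)[C@H]1CC(=O)OC(C)(C)C
A6 | alternative 3 | cis-1,2-dialkenylcyclohex-2-enol (enol ether on the carbinol carbon, substituted isopropenyl on the neighbour) | O[C@]1(/C=C/OCc2ccc(OC)cc2)C=C(CO[Si](C)(C)C(C)(C)C)CC[C@H]1C(=C)CO[Si](c1ccccc1)(c1ccccc1)C(C)(C)C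
A7 | alternative 3 | tert-butyl bromoacetate | BrCC(=O)OC(C)(C)C
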